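0.40 M of starting material, half the south-west charge, with 0.800 equiv of coupling partner: I want the ratio of target to side product in this flask, early and late.

| flask | starting material | coupling partner | remark | time |
|---|---|---|---|---|
| south-west | 0.80 M | 0.80 equiv | run made earlier |  |
| flask | 0.40 M | 0.800 equiv |  | 25 h |

south-west run (percent of the starting material charged)

| time / h | target / % | side product / % |
|---|---|---|
| 0.250 | 1.2 | 0.1 |
| 0.833 | 5.0 | 3.3 |
| 1.33 | 7.4 | 5.0 |
| 2.00 | 9.4 | 6.3 |
| 3.00 | 11.5 | 7.6 |
| 4.00 | 13.0 | 8.7 |
| 5.00 | 14.1 | 9.5 |

(standard deviation of a reading: 0.3 percentage points)

1. ratio of target to side product at 20 min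
2. ratio of target to side product at 25 h

- steps under discussion: coupling partner + intermediate -> side product; starting material + coupling partner <-> intermediate; target <-> isomer of the product; coupling partner + intermediate -> target

Two things in the south-west run seem not to fit together. The target's gain per hour falls by a factor of 5.93 from the interval between 0.250 h and 0.833 h to the last hour, yet target over side product reads 1.52 at 0.833 h and 1.48 at 5.00 h.

The balance of the coupling partner, the limiting reagent, clears this up. It leaves first to the intermediate, then by the two product steps, and both of those carry the same [coupling partner][intermediate], so that factor cancels from their ratio. I call the last reading of target over side product the split, a reading with a scatter of 0.3 percentage points on each product. I see no drift after 0.833 h, so I reckon 1.48 for both times. The first reading adds little, since its side product, 0.1%, is less than the scatter.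

The forecast gives 1.5 at 20 min and 1.45 at 25 h, holding that “Halving the concentration changes the rates, not the selectivity”. My 1.48 differs from it at both times: it is lower at 20 min and higher at 25 h.

The flask gives 1.57 at 20 min and 1.51 at 25 h.

    coupling partner + intermediate → side product (k = 1.30 × 10⁻⁴ /M/s)
    starting material + coupling partner ⇌ intermediate (K = 1.80 /M, k = 9.50 × 10⁻⁴ /M/s)
    target ⇌ isomer of the product (K = 0.220, k = 0.00130 /s)
    coupling partner + intermediate → target (k = 2.40 × 10⁻⁴ /M/s)

At 25 h this flask's rate of using intermediate towards target over that towards side product is 1.8, more than its standing ratio of target to side product of 1.51, while 3.84% stands as isomer of the product. In the neighbour with 3.20 equiv of coupling partner, the split of 1.48 on its 35.1% of side product reckons 51.9% of target, and that neighbour holds 53.1%.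

The numbers in the tables were computed for an exercise; the scatter is artificial.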